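**Plan**

- Labels: ring C1 (C=O), C2 (allyl), C3 (H), C4 (quaternary, bearing OMe and the side chain), C5 (OMe), C6 (H). In the side chain, C8 is the =C(Me) carbon on C4 and C7 is the =CH–Ar carbon.
- Enabling feature: the ring's vinylogous ester C5(OMe)=C6H–C1=O is a methoxyethynyl ketone that has taken up a carbon at C5, and C4 is the γ-carbon of the enone C1(=O)–C2=C3. The target is therefore an isomer of an acyclic ynone, and the first retrosynthetic cut is the ring bond C4–C5.
- Further cuts are C1–C6 (acylation of methoxyacetylide), C2–allyl (Stille), C3–C4 (propiolate plus enal) and C7=C8 (aldol condensation).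
- Forward, the chain is joined in the order C7=C8, C3–C4, C2–allyl, C1–C6. The cyclohexadienone, the only ring made, forms last, when the silyl dienol ether of the ynone closes 6-endo-dig onto its gold-activated ynol ether.
- Stereochemistry: alkene geometries come from E-selective condensation, syn-hydrostannation with retentive coupling, and sterically governed soft enolisation. The racemic C4–H centre carried along the chain is erased on enolisation, and the single stereocentre, (S)-C4, is set in the ring closure by a chiral bisphosphine digold catalyst.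

Key step: step 9

Assumption: the sense of induction of the gold catalyst cannot be derived from precedent. The route is written for the ligand enantiomer that gives 16.

**Step 1**
Reactants: 1 3,4-dimethoxybenzaldehyde; 2 propanal
Product: 3 (E)-3-(3,4-dimethoxyphenyl)-2-methylprop-2-enal
Conditions: NaOH (cat.), MeOH–H2O, slow addition of 2, 0 °C → rt
Reagents that add atoms: none
Why: The crossed aldol (Claisen–Schmidt) condensation of a non-enolisable aldehyde with propanal ends in an E1cB dehydration that should give the conjugated E-enal, with aryl trans to formyl.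

**Step 2**
Reactants: 3 (E)-3-(3,4-dimethoxyphenyl)-2-methylprop-2-enal; 4 ethyl propiolate
Product: 6 (±)-ethyl (E)-6-(3,4-dimethoxyphenyl)-4-hydroxy-5-methylhex-5-en-2-ynoate, via ethyl 3-lithiopropiolate 5 (not isolated)
Conditions: 4, LiHMDS, THF, −78 °C; then 3, −78 °C; aq. work-up
Reagents that add atoms: none
Why: The 1,2-addition of a lithium acetylide to the enal joins C3 to C4, and the racemic carbinol centre is harmless because C4 becomes planar in step 8.

**Step 3**
Reactants: 6 (±)-ethyl (E)-6-(3,4-dimethoxyphenyl)-4-hydroxy-5-methylhex-5-en-2-ynoate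
Product: 7 (±)-ethyl (E)-6-(3,4-dimethoxyphenyl)-4-methoxy-5-methylhex-5-en-2-ynoate
Conditions: MeI, Ag2O, MeCN, rt, dark
Reagents that add atoms: iodomethane, CI
Why: The Purdie methylation (Ag2O/MeI) runs without strong base, so the base-labile γ-hydroxy ynoate should be etherified without isomerising to the γ-oxo enoate.

**Step 4**
Reactants: 7 (±)-ethyl (E)-6-(3,4-dimethoxyphenyl)-4-methoxy-5-methylhex-5-en-2-ynoate
Product: 8 (±)-ethyl (2E,5E)-6-(3,4-dimethoxyphenyl)-4-methoxy-5-methyl-2-(tributylstannyl)hexa-2,5-dienoate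
Conditions: Bu3SnH, Pd(PPh3)4 (2 mol %), THF, 0 °C
Reagents that add atoms: tributyltin hydride, CCCC[SnH](CCCC)CCCC
Why: The palladium-catalysed hydrostannation of an alkynoate is a syn addition that delivers hydrogen to the β-carbon C3 and tin to the α-carbon C2, which should place C4 and the ester cis on C2=C3.

**Step 5**
Reactants: 8 (±)-ethyl (2E,5E)-6-(3,4-dimethoxyphenyl)-4-methoxy-5-methyl-2-(tributylstannyl)hexa-2,5-dienoate; 9 allyl bromide
Product: 10 (±)-ethyl (2Z,5E)-2-allyl-6-(3,4-dimethoxyphenyl)-4-methoxy-5-methylhexa-2,5-dienoate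
Conditions: Pd2(dba)3 (2.5 mol %), AsPh3, CuI (10 mol %), DMF, rt → 40 °C
Reagents that add atoms: none
Why: The Stille coupling of an alkenylstannane with an allyl halide keeps the double-bond geometry and installs the C2 allyl group, and the methyl ethers are too poor as leaving groups to be ionised by zerovalent palladium.

**Step 6**
Reactants: 10 (±)-ethyl (2Z,5E)-2-allyl-6-(3,4-dimethoxyphenyl)-4-methoxy-5-methylhexa-2,5-dienoate
Product: 11 (±)-(2Z,5E)-2-allyl-6-(3,4-dimethoxyphenyl)-N,4-dimethoxy-N,5-dimethylhexa-2,5-dienamide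
Conditions: MeNH(OMe)·HCl, i-PrMgCl, THF, −20 → 0 °C
Reagents that add atoms: N,O-dimethylhydroxylamine hydrochloride, CNOC.Cl
Why: Ester aminolysis by the magnesium amide of N,O-dimethylhydroxylamine (Weinreb amide formation) should leave the alkenes and ethers untouched.

**Step 7**
Reactants: 11 (±)-(2Z,5E)-2-allyl-6-(3,4-dimethoxyphenyl)-N,4-dimethoxy-N,5-dimethylhexa-2,5-dienamide; 12 chloroacetaldehyde dimethyl acetal
Product: 14 (±)-(4Z,7E)-4-allyl-8-(3,4-dimethoxyphenyl)-1,6-dimethoxy-7-methylocta-4,7-dien-1-yn-3-one, via lithium methoxyacetylide 13 (not isolated)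
Conditions: 12, LiNEt2 (3 equiv), THF, 0 °C; then 11, −78 → −20 °C; cold pH 7 buffer
Reagents that add atoms: none
Why: Two eliminations and a deprotonation turn the chloroacetal into the acetylide, and the Weinreb ketone synthesis holds at the chelated tetrahedral adduct until the quench, so a single acylation should join C6 to C1.

**Step 8**
Reactants: 14 (±)-(4Z,7E)-4-allyl-8-(3,4-dimethoxyphenyl)-1,6-dimethoxy-7-methylocta-4,7-dien-1-yn-3-one
Product: 15 tert-butyl{[(3E,5Z,7E)-4-allyl-8-(3,4-dimethoxyphenyl)-1,6-dimethoxy-7-methylocta-3,5,7-trien-1-yn-3-yl]oxy}dimethylsilane (siloxy cis to allyl, alkynyl cis to C3, C4-methoxy cis to C2)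
Conditions: TBSOTf, i-Pr2NEt, Et2O, −78 → −30 °C; filtration through basic alumina
Reagents that add atoms: tert-butyldimethylsilyl triflate, CC(C)(C)[Si](C)(C)OS(=O)(=O)C(F)(F)F
Why: Soft enolisation removes the only acidic hydrogen, the doubly allylic C4–H, and because in the O-silylated Z-enone the bulky siloxy group must point away from C4 while the slim alkynyl group and the smaller C4 substituent (OMe) take the inside positions, one U-shaped dienol ether should form and the C4 centre is erased.

**Step 9**
Reactants: 15 tert-butyl{[(3E,5Z,7E)-4-allyl-8-(3,4-dimethoxyphenyl)-1,6-dimethoxy-7-methylocta-3,5,7-trien-1-yn-3-yl]oxy}dimethylsilane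
Product: 16 (S)-2-allyl-4-[(E)-1-(3,4-dimethoxyphenyl)prop-1-en-2-yl]-4,5-dimethoxycyclohexa-2,5-dien-1-one
Conditions: DTBM-SEGPHOS(AuCl)2 (5 mol %, the enantiomer that gives 4S), AgSbF6 (10 mol %), i-PrOH (1.2 equiv), CH2Cl2, −40 °C
Reagents that add atoms: none
Why: Proposed new method: the cationic monovalent gold complex binds the most electron-rich π-bond, the C5≡C6 ynol ether, and polarises it into a gold-bound methoxyketenium ion electrophilic only at C5; the γ-carbon C4 of the siloxydiene attacks C5 anti to gold, the C1 silyloxocarbenium ion passes its silyl group to i-PrOH, and the proton so released cleaves the C6–Au bond, so that ynone 14 is in the end cycloisomerised to 16. The closest known reaction types are the gold- and palladium-catalysed carbocyclisations of silyl enol ethers onto alkynes, including enantioselective silyloxyenyne cyclisations that set quaternary carbons and 6-endo-dig closures of conjugated dienyne silyl enol ethers, and the ketenium and keteniminium cyclisations of ynol ethers and ynamides; new here are the vinylogous nucleophile, the ynol ether acceptor and the oxygen-bearing quaternary carbon. The cyclohexadienone ring closes in the 6-endo-dig mode, and the anti addition places C4 and C1 cis on C5=C6 as the ring requires. The only stereocentre, C4, is set under catalyst control, since the chiral bisphosphine pocket must distinguish the two faces of the geometrically uniform C3=C4 enol ether, which is why step 8 has to deliver one isomer. The step needs site selectivity for C4–C5 bonding, and the substrate secures it because the ynol ether polarisation excludes attack at C6, attack by C2 or C7 would give a four- or eight-membered ring, the allyl and styryl π-bonds are far weaker nucleophiles than the doubly donor-substituted diene, and the 3E geometry holds C4 within bonding distance of C5. A hindered alcohol in slight excess and the low temperature should keep intermolecular alcohol addition to the ketenium ion slower than the intramolecular closure.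

**Compound list**

1 | 3,4-dimethoxybenzaldehyde | COc1ccc(C=O)cc1OC | starting material
2 | propanal | CCC=O | starting material
3 | (E)-3-(3,4-dimethoxyphenyl)-2-methylprop-2-enal | O=C/C(C)=C/c1ccc(OC)c(OC)c1 | intermediate
4 | ethyl propiolate | C#CC(=O)OCC | starting material
5 | ethyl 3-lithiopropiolate | [Li]C#CC(=O)OCC | intermediate
6 | (±)-ethyl (E)-6-(3,4-dimethoxyphenyl)-4-hydroxy-5-methylhex-5-en-2-ynoate | CCOC(=O)C#CC(O)/C(C)=C/c1ccc(OC)c(OC)c1 | intermediate
7 | (±)-ethyl (E)-6-(3,4-dimethoxyphenyl)-4-methoxy-5-methylhex-5-en-2-ynoate | CCOC(=O)C#CC(OC)/C(C)=C/c1ccc(OC)c(OC)c1 | intermediate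
8 | (±)-ethyl (2E,5E)-6-(3,4-dimethoxyphenyl)-4-methoxy-5-methyl-2-(tributylstannyl)hexa-2,5-dienoate | CCCC[Sn](CCCC)(CCCC)/C(C(=O)OCC)=C/C(OC)/C(C)=C/c1ccc(OC)c(OC)c1 | intermediate
9 | allyl bromide | C=CCBr | starting material
10 | (±)-ethyl (2Z,5E)-2-allyl-6-(3,4-dimethoxyphenyl)-4-methoxy-5-methylhexa-2,5-dienoate | CCOC(=O)/C(CC=C)=C\C(OC)/C(C)=C/c1ccc(OC)c(OC)c1 | intermediate
11 | (±)-(2Z,5E)-2-allyl-6-(3,4-dimethoxyphenyl)-N,4-dimethoxy-N,5-dimethylhexa-2,5-dienamide | CON(C)C(=O)/C(CC=C)=C\C(OC)/C(C)=C/c1ccc(OC)c(OC)c1 | intermediate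
12 | chloroacetaldehyde dimethyl acetal | ClCC(OC)OC | starting material
13 | lithium methoxyacetylide | [Li]C#COC | intermediate
14 | (±)-(4Z,7E)-4-allyl-8-(3,4-dimethoxyphenyl)-1,6-dimethoxy-7-methylocta-4,7-dien-1-yn-3-one | COC#CC(=O)/C(CC=C)=C\C(OC)/C(C)=C/c1ccc(OC)c(OC)c1 | intermediate
15 | tert-butyl{[(3E,5Z,7E)-4-allyl-8-(3,4-dimethoxyphenyl)-1,6-dimethoxy-7-methylocta-3,5,7-trien-1-yn-3-yl]oxy}dimethylsilane | COC#C/C(O[Si](C)(C)C(C)(C)C)=C(\C=C(/OC)\C(C)=C\c1ccc(OC)c(OC)c1)CC=C | intermediate
16 | (S)-2-allyl-4-[(E)-1-(3,4-dimethoxyphenyl)prop-1-en-2-yl]-4,5-dimethoxycyclohexa-2,5-dien-1-one | C=CCC1=C[C@](OC)(/C(C)=C/c2ccc(OC)c(OC)c2)C(OC)=CC1=O | target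

**Totals**

Total step count: 9. Longest linear sequence: 9 steps, from 1.

**Steps most likely to fail**

**Step 9.**
- What may go wrong:
  - Alcohol or trace water could add to the gold-bound ketenium ion faster than C4 does.
  - Protodesilylation could return the ynone.
  - Facial selectivity at C4 could be poor.
- The fallback uses known chemistry, sets out from 11 and returns at 16. It closes the same bond thermally through a ketene.
- Amide 11 is acylated with lithium tert-butoxyacetylide F1 (from tert-butoxyacetylene and n-BuLi) to give the tert-butoxy ynone F2. This is soft-enolised as in step 8 to the silyl dienol ether F3.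
- Heating in toluene at about 90 °C triggers the known retro-ene loss of isobutene from the tert-butyl ynol ether. The dienylketene F4 so formed undergoes the 6π electrocyclisation known from cyclobutenone-based benzannulations, which here stops at the racemic silyloxy cyclohexa-2,4-dienone F5.
- HF·pyridine frees the vinylogous acid F6. Me3SiCHN2 followed by chromatography gives the racemic dienone F7, and preparative HPLC on a chiral phase gives 16.

**Step 8.**
- What may go wrong:
  - The wrong C1=C2 geometry could form.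
  - The amine or the silyl triflate could attack the push–pull alkyne.
  - The product could hydrolyse on isolation.
- The fallback sets out from 14, returns at 16, and needs no defined enol ether.
- Methanol is added across the ynone (cat. NaOMe, MeOH, 0 °C) to give the β,β-dimethoxy enone F8.
- KOt-Bu in THF/t-BuOH removes C4–H reversibly to give the potassium oxidohexatriene F9. Its C1=C2 geometry can equilibrate by proton transfer, so that only the productive isomer is drained.
- The oxido-accelerated 6π electrocyclisation followed by E1cB loss of methoxide gives the racemic dienone F7. This is resolved by HPLC on a chiral phase to 16.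

**Step 7.**
- What may go wrong:
  - The alkoxy ynone could be hydrated, or diethylamine could add to it, during the quench.
  - The hindered amide could convert incompletely.
- The fallback sets out from 10, returns at 14, and makes the C1–C6 bond under neutral, amine-free conditions.
- LiOH saponifies 10 to the dienoic acid F10, and 1-chloro-N,N,2-trimethylpropenylamine converts it into the acid chloride F11.
- A Stille acylation (Pd2(dba)3, tri(2-furyl)phosphine, toluene, rt) with tributyl(methoxyethynyl)stannane F12, made from 13 and Bu3SnCl, gives 14.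

**Further compounds**

F1 | step 9 | lithium tert-butoxyacetylide | [Li]C#COC(C)(C)C
F2 | step 9 | (±)-(4Z,7E)-4-allyl-1-tert-butoxy-8-(3,4-dimethoxyphenyl)-6-methoxy-7-methylocta-4,7-dien-1-yn-3-one | CC(C)(C)OC#CC(=O)/C(CC=C)=C\C(OC)/C(C)=C/c1ccc(OC)c(OC)c1
F3 | step 9 | (3E,5Z,7E)-4-allyl-1-tert-butoxy-3-(tert-butyldimethylsilyloxy)-8-(3,4-dimethoxyphenyl)-6-methoxy-7-methylocta-3,5,7-trien-1-yne | CC(C)(C)OC#C/C(O[Si](C)(C)C(C)(C)C)=C(\C=C(/OC)\C(C)=C\c1ccc(OC)c(OC)c1)CC=C
F4 | step 9 | (3E,5Z,7E)-4-allyl-3-(tert-butyldimethylsilyloxy)-8-(3,4-dimethoxyphenyl)-6-methoxy-7-methylocta-1,3,5,7-tetraen-1-one (dienylketene) | O=C=C/C(O[Si](C)(C)C(C)(C)C)=C(\C=C(/OC)\C(C)=C\c1ccc(OC)c(OC)c1)CC=C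
F5 | step 9 | (±)-4-allyl-3-(tert-butyldimethylsilyloxy)-6-[(E)-1-(3,4-dimethoxyphenyl)prop-1-en-2-yl]-6-methoxycyclohexa-2,4-dien-1-one | C=CCC1=CC(OC)(/C(C)=C/c2ccc(OC)c(OC)c2)C(=O)C=C1O[Si](C)(C)C(C)(C)C
F6 | step 9 | (±)-4-allyl-6-[(E)-1-(3,4-dimethoxyphenyl)prop-1-en-2-yl]-3-hydroxy-6-methoxycyclohexa-2,4-dien-1-one | C=CCC1=CC(OC)(/C(C)=C/c2ccc(OC)c(OC)c2)C(=O)C=C1O
F7 | step 9 | (±)-2-allyl-4-[(E)-1-(3,4-dimethoxyphenyl)prop-1-en-2-yl]-4,5-dimethoxycyclohexa-2,5-dien-1-one | C=CCC1=CC(OC)(/C(C)=C/c2ccc(OC)c(OC)c2)C(OC)=CC1=O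
F8 | step 8 | (±)-(4Z,7E)-4-allyl-8-(3,4-dimethoxyphenyl)-1,1,6-trimethoxy-7-methylocta-1,4,7-trien-3-one | COC(OC)=CC(=O)/C(CC=C)=C\C(OC)/C(C)=C/c1ccc(OC)c(OC)c1
F9 | step 8 | potassium (3E,5Z,7E)-4-allyl-8-(3,4-dimethoxyphenyl)-1,1,6-trimethoxy-7-methylocta-1,3,5,7-tetraen-3-olate | [K+].COC(OC)=C/C([O-])=C(\C=C(/OC)\C(C)=C\c1ccc(OC)c(OC)c1)CC=C
F10 | step 7 | (±)-(2Z,5E)-2-allyl-6-(3,4-dimethoxyphenyl)-4-methoxy-5-methylhexa-2,5-dienoic acid | OC(=O)/C(CC=C)=C\C(OC)/C(C)=C/c1ccc(OC)c(OC)c1
F11 | step 7 | (±)-(2Z,5E)-2-allyl-6-(3,4-dimethoxyphenyl)-4-methoxy-5-methylhexa-2,5-dienoyl chloride | ClC(=O)/C(CC=C)=C\C(OC)/C(C)=C/c1ccc(OC)c(OC)c1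
F12 | step 7 | tributyl(methoxyethynyl)stannane | CCCC[Sn](CCCC)(CCCC)C#COC
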